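Early on, each substrate that goes on to double product takes two partners, so read the charges below by that cost.

    substrate + partner → single product (k1 = 0.0039 /M/s)
    partner + single product → double product (k2 = 0.0074 /M/s)
    partner + double product ⇌ triple product (K3 = 1.2 /M, k3 = 2.7 × 10⁻⁴ /M/s)
    partner + triple product ⇌ idle adduct, settled at all times (K4 = 42 /M)

| setting | beta | alpha | theta |
|---|---|---|---|
| substrate | 0.25 M | 0.25 M | 0.25 M |
| partner | 0.230 M | 0.560 M | 1.40 M |
| time | 2.0 h | 2.0 h | 2.0 h |

* which of these there is most of at the end, counted by the substrate in it, beta (substrate / triple product / single product / double product)
* which of these there is most of at the end, counted by the substrate in it, alpha (substrate / triple product / single product / double product)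
* which of these there is most of at the end, counted by the substrate in it, theta (substrate / triple product / single product / double product)
* final amount of the leader among these, as a percentage of the substrate charged, in beta
* final amount of the leader among these, as a percentage of the substrate charged, in alpha
* final amount of the leader among these, as a percentage of the substrate charged, in theta

- triple product is meant together with its idle adduct
- run time (beta): 2.0 h

**Partner budget.** That cost comes to 217% of the partner charged in beta, 89.3% in alpha and 35.7% in theta. Beta cannot pay it: partner is its limiting reagent, so don't charge beta for triple product. After paying, alpha keeps 10.7% of its partner and theta keeps 64.3%.

**Theta's clock.** In theta the first step starts at 19.7 /h per substrate, while the third, with the partner left after that payment, runs at 0.875 /h. So I count double product as made at once and treat the third step as pseudo-first-order. Over 2.0 h that first round reckons 82.6% of double product converted. But conversion costs partner: in theta nearly all triple product sits as idle adduct, so each conversion takes two partners, and I drop the way back.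

**Second round.** Put 82.6% back in, and theta's free partner falls to 34.8% of its charge, averaging 49.5%. The rate becomes 0.674 /h, and 1.03 h is the halving time of double product by the forward third step at that average partner. My reckoning gives theta 74.0% triple product. Alpha's leftover partner gives a halving time of 11.9 h, longer than its run, so alpha stays with double product. Charge theta for triple product and alpha for double product.

**The forecast.** It names substrate at 42% in beta, double product at 83% in alpha and triple product at 70% in theta, saying “the large excess lets the slow third step run for most of the two hours”. My 74.0% for theta stands above its figure.

**The result.** Beta ends with substrate leading at 41.6%, alpha with double product at 83.5%, and theta with triple product at 70.0%. Theta still holds 39.8% of its partner free at 2.00 h. The halving time 1.03 h had put theta 4.0 percentage points higher. Read the same theta flask at 80 min, and 1.03 h gives 59.2%; that flask holds 57.8% triple product.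

All constants belong to no real substance; no experiment stands behind them.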